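**Retrosynthetic overview**

1. The last C–C bond is C6–C1′ of the side chain: Stille coupling of a C6‑trimethylstannyl enone with the (E)‑allylic bromide of the silyl‑protected arene (from 4‑methoxy‑2‑methylphenol by ortho‑prenylation and SeO2 oxidation). The C5 arm comes from Tsuji–Trost methallylation of a bicyclic 1,3‑dione and Mukaiyama hydration.
2. The 1,3‑dione (C4/C6) comes by oxidation from a 4‑hydroxy‑6‑ketone, the product of one cationic cascade of an epoxide: epoxide opening, cyclobutane‑to‑cyclopentane 1,2‑shift, closure of the six‑membered ring by an enol ether (bond C7–C7a).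
3. Enabling feature: the cyclopentane (C1, C2, C3, C3a, C7a) holds two adjacent methyl‑bearing quaternary carbons, and C3a carries the oxygenated C4. This is the imprint of a ring‑bond shift from a 1‑methylcyclobutyl group to a methyl‑bearing epoxide carbon. The 1,3‑placement of the C4 oxygen and C6 in the six‑membered ring lets an epoxide oxygen start the cascade and a C6 enol ether end it.
4. Ring order: cyclobutane (purchased), then cyclopentane and cyclohexanone together in step 6; the arene is purchased. Absolute configuration comes from a Sharpless epoxidation (step 4) and is passed on by anti migration.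

Key step: step 6

Remark: bicyclic compounds carry the locants of the target throughout (C4 carbonyl carbon, C3a and C7a ring‑fusion carbons, C1′ the side‑chain CH2 on C6), and 2‑substituted 1,3‑diones are written as diketones although they should exist largely as enols.

**Route**

Step 1
Reactants: 1 1‑methylcyclobutane‑1‑carboxylic acid
Product: 2 1‑(1‑methylcyclobutyl)ethan‑1‑one
Conditions: MeLi (2.2 equiv), Et2O, 0 °C to rt; inverse quench into aq. HCl
Reagents that add atoms: methyllithium, [Li]C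
Why: Addition of MeLi to the lithium carboxylate stops at the geminal dilithio alkoxide, which gives the methyl ketone only on protonation (ketone synthesis from a carboxylic acid and an alkyllithium).

Step 2
Reactants: 2 1‑(1‑methylcyclobutyl)ethan‑1‑one; 3 triethyl phosphonoacetate
Product: 4 ethyl (2E)‑3‑(1‑methylcyclobutyl)but‑2‑enoate
Conditions: NaH, THF, reflux
Reagents that add atoms: none
Why: Horner–Wadsworth–Emmons olefination, in which the ester should end trans to the bulky 1‑methylcyclobutyl group (E), as with other tert‑alkyl methyl ketones.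

Step 3
Reactants: 4 ethyl (2E)‑3‑(1‑methylcyclobutyl)but‑2‑enoate
Product: 5 (2E)‑3‑(1‑methylcyclobutyl)but‑2‑en‑1‑ol
Conditions: i‑Bu2AlH (2.2 equiv), CH2Cl2, −78 to 0 °C
Reagents that add atoms: none
Why: 1,2‑Reduction of the conjugated ester by i‑Bu2AlH leaves the alkene geometry untouched.

Step 4
Reactants: 5 (2E)‑3‑(1‑methylcyclobutyl)but‑2‑en‑1‑ol
Product: 6 [(2S,3S)‑3‑methyl‑3‑(1‑methylcyclobutyl)oxiran‑2‑yl]methanol
Conditions: Ti(Oi‑Pr)4 (cat.), L‑(+)‑diethyl tartrate (cat.), t‑BuOOH, 4 Å molecular sieves, CH2Cl2, −20 °C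
Reagents that add atoms: tert‑butyl hydroperoxide, CC(C)(C)OO
Why: Sharpless asymmetric epoxidation: with L‑(+)‑diethyl tartrate the oxygen should be delivered to the alkene face that gives the (2S,3S)‑epoxide of an (E)‑3,3‑disubstituted allylic alcohol, which sets both epoxide stereocentres.

Step 5
Reactants: 6 [(2S,3S)‑3‑methyl‑3‑(1‑methylcyclobutyl)oxiran‑2‑yl]methanol
Product: 8 (2S,3S)‑2‑(2‑ethoxyprop‑2‑en‑1‑yl)‑3‑methyl‑3‑(1‑methylcyclobutyl)oxirane, via epoxy triflate 7 (not isolated)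
Conditions: n‑BuLi (1.0 equiv), Et2O, −78 °C; Tf2O (1.0 equiv), −78 °C; then transfer into CH2=C(OEt)Li (from ethyl vinyl ether and t‑BuLi, THF, −78 to 0 °C), −78 to −40 °C; chromatography on Et3N‑deactivated silica
Reagents that add atoms: 1‑ethoxyvinyllithium, [Li]C(=C)OCC; trifluoromethanesulfonic anhydride, O=S(=O)(OS(=O)(=O)C(F)(F)F)C(F)(F)F (atoms kept only in 7)
Why: The primary triflate formed from the lithium alkoxide should be displaced in an SN2 reaction by 1‑ethoxyvinyllithium (an acetyl anion equivalent) at −78 °C, far faster than the hindered epoxide is opened.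

Step 6
Reactants: 8 (2S,3S)‑2‑(2‑ethoxyprop‑2‑en‑1‑yl)‑3‑methyl‑3‑(1‑methylcyclobutyl)oxirane
Product: 10 (3aR,4S,7aR)‑4‑hydroxy‑3a,7a‑dimethyloctahydro‑6H‑inden‑6‑one, via oxocarbenium aluminate 9 (not isolated)
Conditions: MeAlCl2 (1.5 equiv), CH2Cl2, −78 °C; then aq. HCl, THF, 0 °C
Reagents that add atoms: water, O
Why: Proposed new method: MeAlCl2 should ionise the epoxide at its fully substituted carbon (future C3a) while the antiperiplanar ring C–C bond of the adjacent 1‑methylcyclobutyl group migrates (Wagner–Meerwein 1,2‑shift driven by loss of four‑membered‑ring strain); the tertiary 1,2‑dimethylcyclopentyl cation at C7a is then captured by the CH2 terminus (C7) of the tethered 2‑ethoxyallyl group, and the O‑ethyl oxocarbenium ion 9 is hydrolysed on work‑up. The closest known reaction types are the Lewis‑acid ring‑bond migration of cyclobutyl‑substituted epoxides (α‑pinene oxide type Wagner–Meerwein rearrangement) and epoxide‑initiated cation–olefin cyclisations terminated by enol ethers; their relay through a ring‑expanded cation has not been shown. The cyclopentane (C1, C2, C3, C3a, C7a) is closed by ring expansion of the cyclobutane (1,2‑alkyl shift, four to five atoms), and the cyclohexanone (C3a, C4, C5, C6, C7, C7a) by 6‑endo attack of the enol ether on the cation, forming C7–C7a. C3a is set by migration anti to the breaking C–O bond (inversion at the 3S epoxide carbon, giving 3aR); C7a is set by the three‑atom tether from C4, which can reach only the cation face syn to C4 and so enforces the cis ring fusion with both methyl groups on one face; C4 keeps the epoxide configuration until it is oxidised in step 7. The step needs ring‑bond migration to outrun hydride shift from C4 and direct attack of the enol ether on the epoxide; strain release in the cyclobutane, the absence of hydrogen on the cyclobutane carbon and the unfavourable 5‑endo geometry of direct attack should secure this.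

Step 7
Reactants: 10 (3aR,4S,7aR)‑4‑hydroxy‑3a,7a‑dimethyloctahydro‑6H‑inden‑6‑one
Product: 11 (3aR,7aR)‑3a,7a‑dimethylhexahydro‑1H‑indene‑4,6(2H,5H)‑dione
Conditions: Dess–Martin periodinane, CH2Cl2, rt
Reagents that add atoms: none
Why: Dess–Martin oxidation of the secondary alcohol should give the 1,3‑dione and removes the C4 stereocentre, which has done its work.

Step 8
Reactants: 11 (3aR,7aR)‑3a,7a‑dimethylhexahydro‑1H‑indene‑4,6(2H,5H)‑dione; 12 2‑methylprop‑2‑en‑1‑yl acetate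
Product: 13 (3aR,7aR)‑3a,7a‑dimethyl‑5‑(2‑methylprop‑2‑en‑1‑yl)hexahydro‑1H‑indene‑4,6(2H,5H)‑dione
Conditions: Pd(PPh3)4 (cat.), DBU, toluene, 60 °C
Reagents that add atoms: none
Why: Tsuji–Trost allylation: the soft dione enolate should attack the 2‑methylallyl complex of palladium at carbon, and C5 is the only doubly activated position.

Step 9
Reactants: 13 (3aR,7aR)‑3a,7a‑dimethyl‑5‑(2‑methylprop‑2‑en‑1‑yl)hexahydro‑1H‑indene‑4,6(2H,5H)‑dione
Product: 14 (3aR,7aR)‑3a,7a‑dimethyl‑5‑(2‑methylprop‑2‑en‑1‑yl)‑4‑oxo‑2,3,3a,4,7,7a‑hexahydro‑1H‑inden‑6‑yl trifluoromethanesulfonate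
Conditions: Tf2O, Et3N, CH2Cl2, −78 °C
Reagents that add atoms: trifluoromethanesulfonic anhydride, O=S(=O)(OS(=O)(=O)C(F)(F)F)C(F)(F)F
Why: O‑Sulfonylation of the dione enolate should take place at the C6 oxygen, remote from the quaternary C3a, as with 4,4‑disubstituted cyclohexane‑1,3‑diones.

Step 10
Reactants: 14 (3aR,7aR)‑3a,7a‑dimethyl‑5‑(2‑methylprop‑2‑en‑1‑yl)‑4‑oxo‑2,3,3a,4,7,7a‑hexahydro‑1H‑inden‑6‑yl trifluoromethanesulfonate
Product: 15 (3aR,7aR)‑5‑(2‑hydroxy‑2‑methylpropyl)‑3a,7a‑dimethyl‑4‑oxo‑2,3,3a,4,7,7a‑hexahydro‑1H‑inden‑6‑yl trifluoromethanesulfonate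
Conditions: Co(acac)2 (cat.), PhSiH3, O2 (1 atm), i‑PrOH/THF, rt
Reagents that add atoms: dioxygen, O=O
Why: Mukaiyama hydration: hydrogen‑atom transfer to the 1,1‑disubstituted alkene gives the tertiary radical, which is trapped by O2 and reduced to the Markovnikov alcohol, while the electron‑poor tetrasubstituted enol triflate should be inert.

Step 11
Reactants: 15 (3aR,7aR)‑5‑(2‑hydroxy‑2‑methylpropyl)‑3a,7a‑dimethyl‑4‑oxo‑2,3,3a,4,7,7a‑hexahydro‑1H‑inden‑6‑yl trifluoromethanesulfonate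
Product: 16 (3aR,7aR)‑5‑(2‑hydroxy‑2‑methylpropyl)‑3a,7a‑dimethyl‑6‑(trimethylstannyl)‑1,2,3,3a,7,7a‑hexahydro‑4H‑inden‑4‑one
Conditions: (Me3Sn)2, Pd(PPh3)4 (cat.), LiCl, THF, 65 °C
Reagents that add atoms: hexamethylditin, C[Sn](C)(C)[Sn](C)(C)C
Why: Palladium‑catalysed stannylation of the vinyl triflate with hexamethylditin (oxidative addition, tin‑to‑palladium transmetalation, reductive elimination), with chloride stabilising the alkenylpalladium intermediate.

Step 12
Reactants: 17 4‑methoxy‑2‑methylphenol; 18 1‑bromo‑3‑methylbut‑2‑ene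
Product: 19 4‑methoxy‑2‑methyl‑6‑(3‑methylbut‑2‑en‑1‑yl)phenol
Conditions: NaH, toluene, 0 °C; then 18, rt
Reagents that add atoms: none
Why: ortho‑C‑Alkylation of the sodium phenoxide as a tight ion pair in toluene; the para position and one ortho position are blocked, so the prenyl group should enter at C6 of the phenol.

Step 13
Reactants: 19 4‑methoxy‑2‑methyl‑6‑(3‑methylbut‑2‑en‑1‑yl)phenol
Product: 20 tert‑butyl[4‑methoxy‑2‑methyl‑6‑(3‑methylbut‑2‑en‑1‑yl)phenoxy]dimethylsilane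
Conditions: t‑BuMe2SiCl, imidazole, DMF, 40 °C
Reagents that add atoms: tert‑butyldimethylsilyl chloride, CC(C)(C)[Si](C)(C)Cl
Why: Silylation of the hindered phenol protects it from oxidation in step 14 and from O‑alkylation by the allylic bromide made in step 15.

Step 14
Reactants: 20 tert‑butyl[4‑methoxy‑2‑methyl‑6‑(3‑methylbut‑2‑en‑1‑yl)phenoxy]dimethylsilane
Product: 21 (2E)‑4‑{2‑[(tert‑butyldimethylsilyl)oxy]‑5‑methoxy‑3‑methylphenyl}‑2‑methylbut‑2‑en‑1‑ol
Conditions: SeO2 (cat.), t‑BuOOH, CH2Cl2, 0 °C to rt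
Reagents that add atoms: tert‑butyl hydroperoxide, CC(C)(C)OO
Why: SeO2 allylic oxidation (ene reaction, then [2,3]‑sigmatropic shift) with t‑BuOOH as terminal oxidant is selective for the (E)‑methyl group of a prenyl unit and so fixes the E geometry of the trisubstituted alkene.

Step 15
Reactants: 21 (2E)‑4‑{2‑[(tert‑butyldimethylsilyl)oxy]‑5‑methoxy‑3‑methylphenyl}‑2‑methylbut‑2‑en‑1‑ol
Product: 22 {2‑[(2E)‑4‑bromo‑3‑methylbut‑2‑en‑1‑yl]‑4‑methoxy‑6‑methylphenoxy}(tert‑butyl)dimethylsilane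
Conditions: CBr4, PPh3, CH2Cl2, 0 °C
Reagents that add atoms: tetrabromomethane, BrC(Br)(Br)Br
Why: Appel bromination of the primary allylic alcohol under neutral conditions should proceed without allylic transposition.

Step 16
Reactants: 16 (3aR,7aR)‑5‑(2‑hydroxy‑2‑methylpropyl)‑3a,7a‑dimethyl‑6‑(trimethylstannyl)‑1,2,3,3a,7,7a‑hexahydro‑4H‑inden‑4‑one; 22 {2‑[(2E)‑4‑bromo‑3‑methylbut‑2‑en‑1‑yl]‑4‑methoxy‑6‑methylphenoxy}(tert‑butyl)dimethylsilane
Product: 23 (3aR,7aR)‑6‑[(2E)‑4‑{2‑[(tert‑butyldimethylsilyl)oxy]‑5‑methoxy‑3‑methylphenyl}‑2‑methylbut‑2‑en‑1‑yl]‑5‑(2‑hydroxy‑2‑methylpropyl)‑3a,7a‑dimethyl‑1,2,3,3a,7,7a‑hexahydro‑4H‑inden‑4‑one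
Conditions: Pd2(dba)3 (cat.), AsPh3, CuI (cat.), DMF, 40 °C
Reagents that add atoms: none
Why: Stille coupling: oxidative addition of the allylic bromide to zerovalent palladium, copper‑assisted transfer of the alkenyl group from tin and reductive elimination at the unsubstituted CH2 terminus, which should retain the E geometry.

Step 17
Reactants: 23 (3aR,7aR)‑6‑[(2E)‑4‑{2‑[(tert‑butyldimethylsilyl)oxy]‑5‑methoxy‑3‑methylphenyl}‑2‑methylbut‑2‑en‑1‑yl]‑5‑(2‑hydroxy‑2‑methylpropyl)‑3a,7a‑dimethyl‑1,2,3,3a,7,7a‑hexahydro‑4H‑inden‑4‑one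
Product: 24 (3aR,7aR)‑5‑(2‑hydroxy‑2‑methylpropyl)‑6‑[(2E)‑4‑(2‑hydroxy‑5‑methoxy‑3‑methylphenyl)‑2‑methylbut‑2‑en‑1‑yl]‑3a,7a‑dimethyl‑1,2,3,3a,7,7a‑hexahydro‑4H‑inden‑4‑one
Conditions: KHF2, MeOH, rt
Reagents that add atoms: none
Why: Bifluoride cleaves the aryl silyl ether under nearly neutral conditions, which should spare the tertiary alcohol and the base‑sensitive skipped enone–alkene unit.

**Compound list**

1 | 1‑methylcyclobutane‑1‑carboxylic acid | CC1(CCC1)C(=O)O | starting material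
2 | 1‑(1‑methylcyclobutyl)ethan‑1‑one | CC(=O)C1(C)CCC1 | intermediate
3 | triethyl phosphonoacetate | CCOC(=O)CP(=O)(OCC)OCC | starting material
4 | ethyl (2E)‑3‑(1‑methylcyclobutyl)but‑2‑enoate | CCOC(=O)/C=C(\C)C1(C)CCC1 | intermediate
5 | (2E)‑3‑(1‑methylcyclobutyl)but‑2‑en‑1‑ol | OC/C=C(\C)C1(C)CCC1 | intermediate
6 | [(2S,3S)‑3‑methyl‑3‑(1‑methylcyclobutyl)oxiran‑2‑yl]methanol | OC[C@@H]1O[C@@]1(C)C2(C)CCC2 | intermediate
7 | [(2S,3S)‑3‑methyl‑3‑(1‑methylcyclobutyl)oxiran‑2‑yl]methyl trifluoromethanesulfonate | FC(F)(F)S(=O)(=O)OC[C@@H]1O[C@@]1(C)C2(C)CCC2 | intermediate (not isolated)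
8 | (2S,3S)‑2‑(2‑ethoxyprop‑2‑en‑1‑yl)‑3‑methyl‑3‑(1‑methylcyclobutyl)oxirane | C=C(OCC)C[C@@H]1O[C@@]1(C)C2(C)CCC2 | intermediate
9 | {[(3aR,4S,7aR)‑6‑(ethyloxoniumylidene)‑3a,7a‑dimethyloctahydro‑1H‑inden‑4‑yl]oxy}dichloro(methyl)aluminate (zwitterion) | CC[O+]=C1C[C@H](O[Al-](C)(Cl)Cl)[C@]2(C)CCC[C@]2(C)C1 | intermediate (not isolated)
10 | (3aR,4S,7aR)‑4‑hydroxy‑3a,7a‑dimethyloctahydro‑6H‑inden‑6‑one | O=C1C[C@H](O)[C@]2(C)CCC[C@]2(C)C1 | intermediate
11 | (3aR,7aR)‑3a,7a‑dimethylhexahydro‑1H‑indene‑4,6(2H,5H)‑dione | O=C1CC(=O)[C@]2(C)CCC[C@]2(C)C1 | intermediate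
12 | 2‑methylprop‑2‑en‑1‑yl acetate | CC(=C)COC(C)=O | starting material
13 | (3aR,7aR)‑3a,7a‑dimethyl‑5‑(2‑methylprop‑2‑en‑1‑yl)hexahydro‑1H‑indene‑4,6(2H,5H)‑dione | O=C1C(CC(C)=C)C(=O)[C@]2(C)CCC[C@]2(C)C1 | intermediate
14 | (3aR,7aR)‑3a,7a‑dimethyl‑5‑(2‑methylprop‑2‑en‑1‑yl)‑4‑oxo‑2,3,3a,4,7,7a‑hexahydro‑1H‑inden‑6‑yl trifluoromethanesulfonate | FC(F)(F)S(=O)(=O)OC1=C(CC(C)=C)C(=O)[C@]2(C)CCC[C@]2(C)C1 | intermediate
15 | (3aR,7aR)‑5‑(2‑hydroxy‑2‑methylpropyl)‑3a,7a‑dimethyl‑4‑oxo‑2,3,3a,4,7,7a‑hexahydro‑1H‑inden‑6‑yl trifluoromethanesulfonate | FC(F)(F)S(=O)(=O)OC1=C(CC(C)(C)O)C(=O)[C@]2(C)CCC[C@]2(C)C1 | intermediate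
16 | (3aR,7aR)‑5‑(2‑hydroxy‑2‑methylpropyl)‑3a,7a‑dimethyl‑6‑(trimethylstannyl)‑1,2,3,3a,7,7a‑hexahydro‑4H‑inden‑4‑one | C[Sn](C)(C)C1=C(CC(C)(C)O)C(=O)[C@]2(C)CCC[C@]2(C)C1 | intermediate
17 | 4‑methoxy‑2‑methylphenol | COc1ccc(O)c(C)c1 | starting material
18 | 1‑bromo‑3‑methylbut‑2‑ene | CC(C)=CCBr | starting material
19 | 4‑methoxy‑2‑methyl‑6‑(3‑methylbut‑2‑en‑1‑yl)phenol | COc1cc(C)c(O)c(CC=C(C)C)c1 | intermediate
20 | tert‑butyl[4‑methoxy‑2‑methyl‑6‑(3‑methylbut‑2‑en‑1‑yl)phenoxy]dimethylsilane | COc1cc(C)c(O[Si](C)(C)C(C)(C)C)c(CC=C(C)C)c1 | intermediate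
21 | (2E)‑4‑{2‑[(tert‑butyldimethylsilyl)oxy]‑5‑methoxy‑3‑methylphenyl}‑2‑methylbut‑2‑en‑1‑ol | COc1cc(C)c(O[Si](C)(C)C(C)(C)C)c(C/C=C(\C)CO)c1 | intermediate
22 | {2‑[(2E)‑4‑bromo‑3‑methylbut‑2‑en‑1‑yl]‑4‑methoxy‑6‑methylphenoxy}(tert‑butyl)dimethylsilane | COc1cc(C)c(O[Si](C)(C)C(C)(C)C)c(C/C=C(\C)CBr)c1 | intermediate
23 | (3aR,7aR)‑6‑[(2E)‑4‑{2‑[(tert‑butyldimethylsilyl)oxy]‑5‑methoxy‑3‑methylphenyl}‑2‑methylbut‑2‑en‑1‑yl]‑5‑(2‑hydroxy‑2‑methylpropyl)‑3a,7a‑dimethyl‑1,2,3,3a,7,7a‑hexahydro‑4H‑inden‑4‑one | COc1cc(C)c(O[Si](C)(C)C(C)(C)C)c(C/C=C(\C)CC2=C(CC(C)(C)O)C(=O)[C@]3(C)CCC[C@]3(C)C2)c1 | intermediate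
24 | (3aR,7aR)‑5‑(2‑hydroxy‑2‑methylpropyl)‑6‑[(2E)‑4‑(2‑hydroxy‑5‑methoxy‑3‑methylphenyl)‑2‑methylbut‑2‑en‑1‑yl]‑3a,7a‑dimethyl‑1,2,3,3a,7,7a‑hexahydro‑4H‑inden‑4‑one (CNP0158008.2) | COc1cc(C)c(O)c(C/C=C(\C)CC2=C(CC(C)(C)O)C(=O)[C@]3(C)CCC[C@]3(C)C2)c1 | target

**Step count and risks**

Total step count: 17. Longest linear sequence: 13 steps (steps 1–11, 16, 17); the arene fragment takes steps 12–15.

Steps most likely to fail:

1. Step 6 (key step). Hydride shift from C4 (Meinwald rearrangement) or proton loss from the ring‑expanded cation may outrun ring closure, and full ionisation before migration would erode the transfer of configuration. Any product of non‑stereospecific migration would be a C4 diastereomer of 10 and could be removed before step 7. The fallback uses known chemistry only, sets out from ketone 2 and comes back at dione 11. Reduction of 2 (NaBH4, MeOH) should give 1‑(1‑methylcyclobutyl)ethan‑1‑ol F1. Acid‑catalysed dehydration (H3PO4, heat) with Wagner–Meerwein ring expansion should give 1,2‑dimethylcyclopent‑1‑ene F2. A de Mayo sequence follows: [2+2] photocycloaddition with 2,2,6‑trimethyl‑4H‑1,3‑dioxin‑4‑one (hν, about 300 nm) to the cis‑fused cyclobutane photoadduct F3, then methanolysis with retro‑aldol opening (K2CO3, MeOH) to methyl 2‑(2‑acetyl‑1,2‑dimethylcyclopentyl)acetate F4. Claisen cyclisation (t‑BuOK, THF) should then give the racemic dione, that is 11 together with its enantiomer F5, and 11 would be obtained by preparative chromatography on a chiral stationary phase. This fallback gives up the asymmetric entry but keeps every later step.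

2. Step 16. Slow transfer of the hindered, electron‑poor tetrasubstituted alkenyl group from tin may allow isomerisation of the allylpalladium intermediate (loss of E geometry), homocoupling or protodestannylation. The fallback sets out from bromide 22 and triflate 15 and comes back at 23, with the roles of the partners reversed so that step 11 is skipped. Borylation of 22 (B2pin2, Pd2(dba)3 cat., DMSO, 50 °C) should give the (E)‑allylboronate F6. Suzuki–Miyaura coupling of F6 with 15 (Pd(OAc)2 cat., P(t‑Bu)3, K3PO4, THF/H2O, 40 °C), under conditions chosen for coupling at the boron‑bearing CH2, should give 23.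

3. Step 9. Poor site selection between the two enolate oxygens, or double sulfonylation, would lower the supply of the C6 triflate. The fallback sets out from 13 and comes back at 16, and moves the selection from oxygen to carbon. Oxalyl chloride with catalytic DMF (CH2Cl2, 0 °C) converts 13 by addition–elimination, chloride attacking the more accessible C6, into the 6‑chloro enone F7. Mukaiyama hydration as in step 10 should give the 6‑chloro hydroxy enone F8. Palladium‑catalysed stannylation ((Me3Sn)2, Pd(PPh3)4 cat., dioxane, 90 °C) should then return to 16.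

**Further compounds**

F1 | step 6 | 1‑(1‑methylcyclobutyl)ethan‑1‑ol (racemic) | CC(O)C1(C)CCC1
F2 | step 6 | 1,2‑dimethylcyclopent‑1‑ene | CC1=C(C)CCC1
F3 | step 6 | cyclobutane photoadduct of F2 and 2,2,6‑trimethyl‑4H‑1,3‑dioxin‑4‑one, C5 and C6 of the dioxinone joined to the two methyl‑bearing carbons of F2, both ring fusions cis, the two outer rings anti (racemic; the enantiomer leading to 11 is drawn) | CC1(C)OC(=O)[C@H]2[C@@](C)(O1)[C@]3(C)CCC[C@]23C
F4 | step 6 | methyl 2‑[(1R,2R)‑2‑acetyl‑1,2‑dimethylcyclopentyl]acetate (racemic; the enantiomer leading to 11 is drawn) | CC(=O)[C@]1(C)CCC[C@]1(C)CC(=O)OC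
F5 | step 6 | (3aS,7aS)‑3a,7a‑dimethylhexahydro‑1H‑indene‑4,6(2H,5H)‑dione | O=C1CC(=O)[C@@]2(C)CCC[C@@]2(C)C1
F6 | step 16 | tert‑butyl{4‑methoxy‑2‑methyl‑6‑[(2E)‑3‑methyl‑4‑(4,4,5,5‑tetramethyl‑1,3,2‑dioxaborolan‑2‑yl)but‑2‑en‑1‑yl]phenoxy}dimethylsilane | COc1cc(C)c(O[Si](C)(C)C(C)(C)C)c(C/C=C(\C)CB2OC(C)(C)C(C)(C)O2)c1
F7 | step 9 | (3aR,7aR)‑6‑chloro‑3a,7a‑dimethyl‑5‑(2‑methylprop‑2‑en‑1‑yl)‑1,2,3,3a,7,7a‑hexahydro‑4H‑inden‑4‑one | ClC1=C(CC(C)=C)C(=O)[C@]2(C)CCC[C@]2(C)C1
F8 | step 9 | (3aR,7aR)‑6‑chloro‑5‑(2‑hydroxy‑2‑methylpropyl)‑3a,7a‑dimethyl‑1,2,3,3a,7,7a‑hexahydro‑4H‑inden‑4‑one | ClC1=C(CC(C)(C)O)C(=O)[C@]2(C)CCC[C@]2(C)C1
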